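The closed, stirred vessel is charged with starting material, which becomes single ring. The single ring then fades, and in epsilon, charged stronger than gamma, its highest reading stands lower.

| flask | starting material | remark | time |
|---|---|---|---|
| gamma | 0.025 M | run made earlier |  |
| epsilon | 0.038 M | run made earlier |  |
| flask | 0.050 M |  | 12 d |

| run | time / d | single ring / % | starting material / % |
|---|---|---|---|
| gamma | 0.500 | 33.9 | 44.2 |
| gamma | 1.04 | 49.4 | 23.6 |
| gamma | 2.50 | 53.7 | 7.2 |
| gamma | 6.00 | 29.0 | 0.7 |
| gamma | 15.0 | 6.8 | 0 |
| epsilon | 0.500 | 33.1 | 38.5 |
| epsilon | 1.04 | 45.0 | 20.6 |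
| epsilon | 2.50 | 48.9 | 6.1 |
| epsilon | 6.00 | 28.2 | 1.5 |
| epsilon | 15.0 | 5.9 | 0.4 |

(readings scatter by 0.5 percentage points)

- time up to 12 d at which single ring stands highest
- the amount of single ring, in percent of the starting material charged, at that time
- earliest time at which at least nineteen twentieths of that best amount are there, in d
- latest time at which they still are, in d

- a reading or a percentage of single ring counts all its forms, free or not
- a reading of starting material is of its free form alone

1. Our first way. In each earlier run the highest reading of single ring stands at 2.50 d: 53.7% in gamma, 48.9% in epsilon. The charge penalty is the rise of the reciprocal of that top fraction for each mol/L more of c(starting material): 14.1 L mol⁻¹. Carried from gamma to the flask's 0.050 M, it gives a top of 45.2%.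

2. Our second way counts half-lives. The two latest readings of single ring in epsilon give a half-life of 3.99 d. So 28.2% at 6.00 d, carried back 0.877 half-lives to 2.50 d, gives 51.8%. The two runs stand within 0.8 percentage points at that late time, so this way promises the flask the same 51.8%.

3. The two ways part by 6.6 points. Tried on epsilon itself, the second way claims 51.8% where the reading was 48.9%, so it is the one that cheats. The readings of the two runs differ by 4.8 points at 2.50 d and by 0.8 points at 6.00 d, less at the later time, so the later reading shows the charge less than the top does. We keep 45.2%.

4. The forecast extrapolates the reciprocal too, but lands higher than we do: 46% (range 43% to 48.5%) at 2 d, in a window from 1.3 d to 2.9 d. It reads the late tail of free starting material as some of it “held reversibly and released slowly”.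

The flask gives 47.7% at 1.92 d, with the window from 1.24 d to 2.84 d. These lie inside the forecast's ranges.

    2 starting material → open dimer (k = 9.27 × 10⁻⁵ L mol⁻¹ s⁻¹)
    single ring ⇌ isomer of the product (K = 20.8, k = 2.85 × 10⁻⁶ s⁻¹)
    starting material → single ring (k = 1.25 × 10⁻⁵ s⁻¹)
    open dimer → ring dimer (k = 2.71 × 10⁻⁶ s⁻¹)
    starting material + open dimer → open trimer (k = 3.13 × 10⁻⁴ L mol⁻¹ s⁻¹)
    starting material + single ring ⇌ idle adduct, settled at all times (K = 43.3 L mol⁻¹)

The flask tops out 2.5 points above our 45.2%, so from gamma's reading to the flask the penalty comes to 9.40 L mol⁻¹, less than the 14.1 L mol⁻¹ read from the two runs. Now take a neighbouring flask, changed in its charge to 0.020 M. Gamma's reading and 14.1 L mol⁻¹ give it 55.8%, and its single ring tops out at 55.9%.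

All runs were computed for substances that don't exist.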